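Remarks. Carbons are numbered as in eudesmane: C10 is the quaternary ring-fusion carbon, C14 its CH2OH, C5 the ring-fusion CH, C7 the isopropenyl-bearing CH, C15 the vinylic methyl. Ring A is C1–C5/C10 and ring B is C5–C10. In this numbering the target is (1R,2S,5R,7S,9S,10S). Assumption: 1, 2, 6 (as formalin or paraformaldehyde), 9, 13 and (−)-diisopinocampheylborane are taken as commercial.

## Structural features

The target is a trans-fused decalin of the eudesmane type. Ring A is a cyclohexene with a trisubstituted C3=C4 olefin carrying the C15 methyl; ring B is a cyclohexane carrying an isopropenyl group at C7. There are six stereocentres. C2, C1, C10 and C9 are contiguous, C5 is adjacent to C10, and C7 is 1,3 to both C5 and C9. C10 is quaternary, carries the free CH2OH (C14) and is flanked by the oxygenated carbons C1 and C9, so the molecule contains a neopentyl 2-(hydroxymethyl)-1,3-diol array. C14 is axial and anti to H5. The C1 oxygen is equatorial and cis to C14; the C2 oxygen is pseudo-axial and cis to O1; the C9 acetate is axial and syn-diaxial to the axial C7 isopropenyl group, which lies on the face opposite C14. The four oxygens are in three different states (C1 isovalerate, C2 allylic acetate, C9 acetate, free primary C14–OH), so 1,2- and 1,3-acyl migration under basic conditions and ionisation of the allylic acetate under acid are the fragile points. The two olefins exclude hydrogenolysis. The real difficulty is the quaternary C10 in its correct relation to C5 (trans fusion) and C7, together with the differentiation of its two oxygenated one-carbon neighbours (C14 against C1) and of the esters.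

## Logic of the disconnections

**20 ⇒ 19 ⇒ 18.** The C14 O–Si bond and the C9 O–acetyl bond are cut last. The free primary alcohol must appear only when all secondary oxygens are acylated, and under non-basic conditions, so that no acyl group migrates to C14. This demands a fluoride-labile group on C14 that survives the whole route.

**18 ⇒ 17.** The C9–H bond and the C1 O–acyl bond are cut together, which leads back to a C9 ketone and a free C1 hydroxyl. Both can then be made in one redox-neutral step, in which the C1 oxygen carries the acyl precursor and delivers hydride across to C9. The forward step must give the axial C9 alcohol, anti to O1.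

**17 ⇒ 16.** The C2 O–acetyl bond is cut. The forward step must acylate the allylic, less hindered C2 hydroxyl of a cis-diol in preference to the neopentyl C1 hydroxyl.

**16 ⇒ 15.** The C3=C4 bond of ring A is cut (ring-closing metathesis). This turns the decalin into a monocyclic ring B ketone carrying two olefin-terminated arms on C10 and C5. The arms must be trans on ring B for the fusion to become trans.

**15 ⇒ 12 + 13.** The C1–C2 bond is cut, which removes both ring A carbinol stereocentres at once. The forward step must add a three-carbon, oxygen-bearing allyl unit to a neopentyl aldehyde with anti diastereoselectivity and reagent-controlled facial selectivity. The anti relation of the open chain becomes the cis-diol of ring A.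

**12 ⇒ 11 ⇒ 8 + 9 + 6 (key).** The C5–C4 and C10–C1 bonds are cut in one operation. This reduces the problem to a cyclohexenone that already carries C14 and C7, an isopropenyl nucleophile and a one-carbon electrophile. The forward step must add the nucleophile trans to the C7 substituent and the electrophile trans to the new C5 substituent. The C14 arm arrives silylated and the C1 arm arrives free, so the two CH2O arms on C10 are different from the moment the quaternary centre exists.

**8 ⇒ 5 + 6, and 5 ⇒ 3 ⇒ 1 + 2.** The C10–C14 bond is cut (α-hydroxymethylation of an enone), then the C5=C10 unsaturation, then the C7–C11 bond (catalytic asymmetric conjugate addition). The demands are regioselective desaturation away from C7 and one enantioselective step that sets C7, the only stereocentre not set by substrate or reagent control later.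

## Other disconnections considered

**Alternative 1:** Robinson annulation, the first plan that comes to mind. It cuts C1–C10 and C4–C5. In the forward sense (+)-dihydrocarvone A1 and ethyl vinyl ketone A2 would give the enone A3 (10-epi-α-cyperone series), which has the correct C7/C10 relationship. The annulation builds ring A but none of the oxygenation: A3 has C14 as a methyl, C9 as an unactivated methylene, no oxygen at C1 or C2, and a C3 ketone with a C4=C5 olefin where the target has a C3=C4 olefin and a C5 stereocentre. Four C–H oxidations (one on an angular methyl), an enone transposition and a late C5 stereocentre would follow. The chosen plan instead has C9, C14 and C1 oxygenated when the quaternary centre is formed.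

**Alternative 2:** intramolecular Diels–Alder reaction. It cuts C5–C10 and C1–C2. The triene A4 (a (Z)-β-acyloxy enal dienophile tethered through C6–C9 to an (E,E)-1-acetoxy diene) would give the decalin aldehyde A5, setting C1, C2, C5 and C10 at once. The grounds against it are mechanistic and practical. Both diene and dienophile are donor-substituted, so the cycloaddition is electronically unassisted and would need temperatures at which enol esters and the skipped polyene are not safe. The trans fusion requires one specific endo/exo mode relative to the C9 substituent. A4 needs three geometrically defined olefins and two stereocentres before the key step, which is more steps than the whole chosen route up to its key step.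

**Alternative 3:** transannular cyclisation of a germacrane. It cuts C5–C10. Lewis-acid opening of the 1,10-epoxygermacra-4-ene A6 would form C5–C10 across the ten-membered ring and, after loss of H3, give the eudesmenol A7. The cationic centre at C10 carries two β-oxygen substituents (C9 acetate and C14 silyl ether). That slows ionisation and invites participation of the C9 acetate. Proton loss from the C4 cation can give Δ3, Δ4 or Δ4(15) olefins. A6 is a ten-membered ring with five substituents and an (E)-olefin that has to be made first. The chosen plan sets the same C5/C10 relationship on a six-membered ring by two sequential anti additions.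

Key step: step 5

## Steps

**Step 1**
Reactants: 1 cyclohex-2-en-1-one; 2 isopropenylboronic acid pinacol ester
Product: 3 (S)-3-(prop-1-en-2-yl)cyclohexan-1-one
Conditions: [Rh(cod)Cl]2 (2.5 mol %), (S)-BINAP (6 mol %), KOH (10 mol %), dioxane/H2O 10:1, 60 °C
Reagents that add atoms: none
Why: Hayashi–Miyaura rhodium-catalysed asymmetric 1,4-addition of an alkenylboronate to a cyclic enone; the BINAP–Rh–alkenyl species should add to one enantioface of 1 and set C7 as (S), in the sense known for (S)-BINAP and 3-substituted cyclohexanones (the ligand antipode is chosen to give (S)-3).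

**Step 2**
Reactants: 3 (S)-3-(prop-1-en-2-yl)cyclohexan-1-one
Product: 5 (S)-5-(prop-1-en-2-yl)cyclohex-2-en-1-one, via trimethylsilyl enol ether 4 (not isolated)
Conditions: LDA, TMSCl (internal quench), THF, −78 °C; then Pd(OAc)2 (10 mol %), O2 (1 atm), DMSO, 25 °C
Reagents that add atoms: none
Why: Kinetic deprotonation at the α-methylene remote from the C7 substituent (C10) should give 4, and Saegusa–Ito oxidation in its catalytic aerobic form converts it into the C5=C10 enone; C7 is not touched.

**Step 3**
Reactants: 5 (S)-5-(prop-1-en-2-yl)cyclohex-2-en-1-one; 6 formaldehyde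
Product: 7 (S)-2-(hydroxymethyl)-5-(prop-1-en-2-yl)cyclohex-2-en-1-one
Conditions: aq. HCHO (37 %), DMAP (10 mol %), THF/H2O, 25 °C
Reagents that add atoms: none
Why: Morita–Baylis–Hillman hydroxymethylation of a cyclic enone; it attaches C14 to C10 without creating a stereocentre.

**Step 4**
Reactants: 7 (S)-2-(hydroxymethyl)-5-(prop-1-en-2-yl)cyclohex-2-en-1-one
Product: 8 (S)-2-{[(tert-butyldimethylsilyl)oxy]methyl}-5-(prop-1-en-2-yl)cyclohex-2-en-1-one
Conditions: TBSCl, imidazole, CH2Cl2, 0 °C
Reagents that add atoms: tert-butyldimethylsilyl chloride, CC(C)(C)[Si](C)(C)Cl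
Why: Standard silylation of a primary allylic alcohol; the silyl ether marks C14 and is only removed in the last step.

**Step 5**
Reactants: 8 (S)-2-{[(tert-butyldimethylsilyl)oxy]methyl}-5-(prop-1-en-2-yl)cyclohex-2-en-1-one; 9 isopropenylmagnesium bromide; 6 formaldehyde
Product: 11 (2S,3R,5S)-2-{[(tert-butyldimethylsilyl)oxy]methyl}-2-(hydroxymethyl)-3,5-di(prop-1-en-2-yl)cyclohexan-1-one, via bromomagnesium enolate 10 (not isolated)
Conditions: 9 (1.6 equiv), CuBr·SMe2 (20 mol %), THF, −78 → −40 °C; then monomeric 6 (gas, from cracked paraformaldehyde, excess), −78 → −30 °C; sat. aq. NH4Cl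
Reagents that add atoms: none
Why: Copper-catalysed 1,4-addition of 9 to 8 (π-complex, oxidative addition at C5, reductive elimination) gives the tetrasubstituted bromomagnesium enolate 10, which is trapped in the same flask at C10 by monomeric formaldehyde in an aldol addition. The closest known reaction type is the tandem vicinal difunctionalisation of cyclic enones (conjugate addition–enolate trapping, as in three-component prostaglandin syntheses and cuprate/alkylation sequences on carvone). No ring is closed; the step forms the two C–C bonds C5–C4 and C10–C1 on adjacent carbons of ring B and creates C5 and the quaternary C10. C5 is controlled by C7: axial attack on the half-chair of 8 that holds the C7 isopropenyl group pseudo-equatorial places the new substituent trans to it. C10 is controlled by C5: in 10 the new C5 substituent is pseudo-axial (allylic strain with the C14 arm), so formaldehyde should attack axially from the opposite face, and the new CH2OH arm (C1) ends trans to C4 and cis to the C7 isopropenyl group, while the resident silylated arm becomes C14. The step needs 1,4- over 1,2-addition (copper), C- over O-hydroxymethylation and capture before loss of silanolate from 10 (small non-enolisable electrophile, low temperature). The anti arrangement of the two new bonds is what later allows the trans ring fusion; a cycloaddition across C5=C10 would give the cis relationship.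

**Step 6**
Reactants: 11 (2S,3R,5S)-2-{[(tert-butyldimethylsilyl)oxy]methyl}-2-(hydroxymethyl)-3,5-di(prop-1-en-2-yl)cyclohexan-1-one
Product: 12 (1R,4S,6R)-1-{[(tert-butyldimethylsilyl)oxy]methyl}-2-oxo-4,6-di(prop-1-en-2-yl)cyclohexane-1-carbaldehyde
Conditions: Dess–Martin periodinane, NaHCO3, CH2Cl2, 0 → 25 °C
Reagents that add atoms: none
Why: Dess–Martin oxidation of a primary neopentyl alcohol under buffered conditions; C10 is quaternary, so the β-keto aldehyde cannot enolise or epimerise.

**Step 7**
Reactants: 12 (1R,4S,6R)-1-{[(tert-butyldimethylsilyl)oxy]methyl}-2-oxo-4,6-di(prop-1-en-2-yl)cyclohexane-1-carbaldehyde; 13 allenylboronic acid pinacol ester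
Product: 15 (2R,3R,5S)-2-{[(tert-butyldimethylsilyl)oxy]methyl}-2-[(1R,2S)-1,2-dihydroxybut-3-en-1-yl]-3,5-di(prop-1-en-2-yl)cyclohexan-1-one, via boron adduct 14 (not isolated)
Conditions: 13, (−)-Ipc2BH [from (+)-α-pinene], Et2O, 0 °C; then 12, −78 °C; then 3 M NaOH, 30 % H2O2, 0 → 25 °C
Reagents that add atoms: hydrogen peroxide, OO
Why: Brown anti-α-hydroxyallylation: hydroboration of 13 gives the (E)-γ-borylallylborane, which should add through a chair transition state to the aldehyde (anti) on its Si face (the usual sense of the (+)-α-pinene-derived Ipc2B-allyl reagents), setting C1 as (R). Oxidation of the C2–B bond with retention gives C2 as (S). The ketone does not react at −78 °C.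

**Step 8**
Reactants: 15 (2R,3R,5S)-2-{[(tert-butyldimethylsilyl)oxy]methyl}-2-[(1R,2S)-1,2-dihydroxybut-3-en-1-yl]-3,5-di(prop-1-en-2-yl)cyclohexan-1-one
Product: 16 (1R,2S,5R,7S,10R)-14-[(tert-butyldimethylsilyl)oxy]-1,2-dihydroxyeudesma-3,11-dien-9-one
Conditions: Grubbs second-generation catalyst (5 mol %), CH2Cl2, 40 °C
Reagents that add atoms: none
Why: Ring-closing metathesis between the vinyl group on C2 and the isopropenyl group on C5 forms the trisubstituted C3=C4 olefin in a six-membered ring. The two arms are trans on ring B, so the fusion is trans. The C7 isopropenyl group could only close a bridged eight-membered ring and should stay untouched.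

**Step 9**
Reactants: 16 (1R,2S,5R,7S,10R)-14-[(tert-butyldimethylsilyl)oxy]-1,2-dihydroxyeudesma-3,11-dien-9-one
Product: 17 (1R,2S,5R,7S,10R)-14-[(tert-butyldimethylsilyl)oxy]-1-hydroxy-9-oxoeudesma-3,11-dien-2-yl acetate
Conditions: Ac2O (1.05 equiv), pyridine, CH2Cl2, 0 °C
Reagents that add atoms: acetic anhydride, CC(=O)OC(C)=O
Why: Selective acylation of the allylic, pseudo-axial C2 hydroxyl in preference to the C1 hydroxyl, which is neopentyl (next to the quaternary C10) and more hindered.

**Step 10**
Reactants: 17 (1R,2S,5R,7S,10R)-14-[(tert-butyldimethylsilyl)oxy]-1-hydroxy-9-oxoeudesma-3,11-dien-2-yl acetate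
Product: 18 (1R,2S,5R,7S,9S,10S)-2-acetoxy-14-[(tert-butyldimethylsilyl)oxy]-9-hydroxyeudesma-3,11-dien-1-yl 3-methylbutanoate
Conditions: 3-methylbutanal (5 equiv), SmI2 (30 mol %), THF, −10 °C
Reagents that add atoms: 3-methylbutanal, CC(C)CC=O
Why: Evans–Tishchenko reduction: the samarium-bound hemiacetal formed from the C1 hydroxyl and the aldehyde transfers its hydride intramolecularly to the C9 ketone and becomes the C1 isovalerate. O1 is equatorial and lies on the C14 side of the C9 carbonyl plane, so hydride should arrive on that face and give the axial (9S) alcohol anti to O1. Any acetyl migration between O2 and O1 is drained through the isomer with free C1–OH, the only one that can react.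

**Step 11**
Reactants: 18 (1R,2S,5R,7S,9S,10S)-2-acetoxy-14-[(tert-butyldimethylsilyl)oxy]-9-hydroxyeudesma-3,11-dien-1-yl 3-methylbutanoate
Product: 19 (1R,2S,5R,7S,9S,10S)-2,9-diacetoxy-14-[(tert-butyldimethylsilyl)oxy]eudesma-3,11-dien-1-yl 3-methylbutanoate
Conditions: Ac2O, DMAP, Et3N, CH2Cl2, 25 → 40 °C
Reagents that add atoms: acetic anhydride, CC(=O)OC(C)=O
Why: DMAP-catalysed acetylation of the only free hydroxyl, a hindered axial secondary alcohol; no other nucleophilic site is present.

**Step 12**
Reactants: 19 (1R,2S,5R,7S,9S,10S)-2,9-diacetoxy-14-[(tert-butyldimethylsilyl)oxy]eudesma-3,11-dien-1-yl 3-methylbutanoate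
Product: 20 (1R,2S,5R,7S,9S,10S)-2,9-diacetoxy-14-hydroxyeudesma-3,11-dien-1-yl 3-methylbutanoate (CNP0257109.1)
Conditions: HF·pyridine, pyridine, THF, 0 → 25 °C
Reagents that add atoms: none
Why: Fluoride cleavage of the primary silyl ether in a buffered, non-basic medium, so that no alkoxide is formed and the esters at C1 and C9 should not migrate to C14.

## Compound list

1 | cyclohex-2-en-1-one | O=C1C=CCCC1 | starting material
2 | isopropenylboronic acid pinacol ester | C=C(C)B1OC(C)(C)C(C)(C)O1 | starting material
3 | (S)-3-(prop-1-en-2-yl)cyclohexan-1-one | C=C(C)[C@@H]1CC(=O)CCC1 | intermediate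
4 | (S)-trimethyl{[5-(prop-1-en-2-yl)cyclohex-1-en-1-yl]oxy}silane | C=C(C)[C@@H]1CC(O[Si](C)(C)C)=CCC1 | intermediate (not isolated)
5 | (S)-5-(prop-1-en-2-yl)cyclohex-2-en-1-one | C=C(C)[C@@H]1CC(=O)C=CC1 | intermediate
6 | formaldehyde | C=O | starting material
7 | (S)-2-(hydroxymethyl)-5-(prop-1-en-2-yl)cyclohex-2-en-1-one | C=C(C)[C@@H]1CC(=O)C(CO)=CC1 | intermediate
8 | (S)-2-{[(tert-butyldimethylsilyl)oxy]methyl}-5-(prop-1-en-2-yl)cyclohex-2-en-1-one | C=C(C)[C@@H]1CC(=O)C(CO[Si](C)(C)C(C)(C)C)=CC1 | intermediate
9 | isopropenylmagnesium bromide | C=C(C)[Mg]Br | starting material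
10 | bromomagnesium (3R,5S)-2-{[(tert-butyldimethylsilyl)oxy]methyl}-3,5-di(prop-1-en-2-yl)cyclohex-1-en-1-olate | C=C(C)[C@@H]1CC(O[Mg]Br)=C(CO[Si](C)(C)C(C)(C)C)[C@H](C1)C(C)=C | intermediate (not isolated)
11 | (2S,3R,5S)-2-{[(tert-butyldimethylsilyl)oxy]methyl}-2-(hydroxymethyl)-3,5-di(prop-1-en-2-yl)cyclohexan-1-one | C=C(C)[C@@H]1CC(=O)[C@@](CO)(CO[Si](C)(C)C(C)(C)C)[C@H](C1)C(C)=C | intermediate
12 | (1R,4S,6R)-1-{[(tert-butyldimethylsilyl)oxy]methyl}-2-oxo-4,6-di(prop-1-en-2-yl)cyclohexane-1-carbaldehyde | C=C(C)[C@@H]1CC(=O)[C@@](C=O)(CO[Si](C)(C)C(C)(C)C)[C@H](C1)C(C)=C | intermediate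
13 | allenylboronic acid pinacol ester (4,4,5,5-tetramethyl-2-(propa-1,2-dien-1-yl)-1,3,2-dioxaborolane) | C=C=CB1OC(C)(C)C(C)(C)O1 | starting material
14 | adduct of 12: C1–O–B(Ipc)2 borinate with a pinacolboryl group on C2 (configuration as in 15) | C=C(C)[C@@H]1CC(=O)[C@@]([C@@H](OB([C@@H]2C[C@@H]3C[C@H]([C@H]2C)C3(C)C)[C@@H]2C[C@@H]3C[C@H]([C@H]2C)C3(C)C)[C@@H](B2OC(C)(C)C(C)(C)O2)C=C)(CO[Si](C)(C)C(C)(C)C)[C@H](C1)C(C)=C | intermediate (not isolated)
15 | (2R,3R,5S)-2-{[(tert-butyldimethylsilyl)oxy]methyl}-2-[(1R,2S)-1,2-dihydroxybut-3-en-1-yl]-3,5-di(prop-1-en-2-yl)cyclohexan-1-one | C=C(C)[C@@H]1CC(=O)[C@@]([C@@H](O)[C@@H](O)C=C)(CO[Si](C)(C)C(C)(C)C)[C@H](C1)C(C)=C | intermediate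
16 | (1R,2S,5R,7S,10R)-14-[(tert-butyldimethylsilyl)oxy]-1,2-dihydroxyeudesma-3,11-dien-9-one | C=C(C)[C@@H]1CC(=O)[C@@]2(CO[Si](C)(C)C(C)(C)C)[C@H](C1)C(C)=C[C@H](O)[C@@H]2O | intermediate
17 | (1R,2S,5R,7S,10R)-14-[(tert-butyldimethylsilyl)oxy]-1-hydroxy-9-oxoeudesma-3,11-dien-2-yl acetate | C=C(C)[C@@H]1CC(=O)[C@@]2(CO[Si](C)(C)C(C)(C)C)[C@H](C1)C(C)=C[C@H](OC(C)=O)[C@@H]2O | intermediate
18 | (1R,2S,5R,7S,9S,10S)-2-acetoxy-14-[(tert-butyldimethylsilyl)oxy]-9-hydroxyeudesma-3,11-dien-1-yl 3-methylbutanoate | C=C(C)[C@@H]1C[C@H](O)[C@@]2(CO[Si](C)(C)C(C)(C)C)[C@H](C1)C(C)=C[C@H](OC(C)=O)[C@@H]2OC(=O)CC(C)C | intermediate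
19 | (1R,2S,5R,7S,9S,10S)-2,9-diacetoxy-14-[(tert-butyldimethylsilyl)oxy]eudesma-3,11-dien-1-yl 3-methylbutanoate | C=C(C)[C@@H]1C[C@H](OC(C)=O)[C@@]2(CO[Si](C)(C)C(C)(C)C)[C@H](C1)C(C)=C[C@H](OC(C)=O)[C@@H]2OC(=O)CC(C)C | intermediate
20 | (1R,2S,5R,7S,9S,10S)-2,9-diacetoxy-14-hydroxyeudesma-3,11-dien-1-yl 3-methylbutanoate (CNP0257109.1) | C=C(C)[C@@H]1C[C@H](OC(C)=O)[C@@]2(CO)[C@H](C1)C(C)=C[C@H](OC(C)=O)[C@@H]2OC(=O)CC(C)C | target

## Step count and least certain steps

Total: 12 steps. Longest linear sequence: 12 steps (1 → 20); compounds 2, 6, 9 and 13 are used as purchased.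

**Step 5 (key step).** The most likely failure is loss of silanolate from enolate 10 (E1cB, giving the α-methylene ketone), or simple protonation of 10. The cause is that capture by gaseous formaldehyde at the hindered tetrasubstituted enolate carbon is slow. Fallback: starting from 8 and 9, the conjugate addition is run in the presence of TMSCl and the product is isolated as the trimethylsilyl enol ether F1. F1 is then hydroxymethylated under Lewis-acid catalysis (aqueous 6, Sc(OTf)3, THF/H2O; Mukaiyama aldol), so that C–C bond formation no longer passes through a basic metal enolate. The sequence returns to the route at 11.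

**Step 2.** The most likely failure is poor regioselectivity of the kinetic enolisation of 3 (C8 against C10), because both α-positions are methylenes and differ only by a β-substituent. Fallback: the position of the unsaturation is fixed before the stereocentre is made. Starting from 1, sulfenylation of the kinetic α′-enolate (LDA, PhSSO2Ph) gives 6-(phenylsulfanyl)cyclohex-2-en-1-one F2. The same rhodium-catalysed addition of 2 gives the sulfide ketone F3. Oxidation (mCPBA, −78 °C) gives the sulfoxide F4, and thermal syn-elimination (toluene, CaCO3, 110 °C) returns to the route at 5.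

**Step 7.** The most likely failures are slow addition of the bulky Ipc2B reagent to the neopentyl aldehyde and retro-aldol cleavage of the C1–C10 bond during the basic peroxide oxidation, since the adduct is a β-alkoxy ketone with a quaternary α-carbon. Fallback: starting from 12, an indium-mediated Barbier α-acetoxyallylation with 3-bromoprop-1-enyl acetate in THF/H2O is used; it is neutral and needs no oxidation. It would give the C2 monoacetate F5 directly, under substrate control only, so the anti isomer may have to be separated from syn material. Ring-closing metathesis of F5 (Grubbs second-generation catalyst) returns to the route at 17.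

**Step 9.** The most likely failure is over-acylation or acylation at O1 followed by acetyl migration within the cis-diol, because the rate difference between the two hydroxyls rests on sterics alone. Fallback: starting from 16, the cyclic methyl orthoacetate F6 is formed (MeC(OMe)3, CSA, CH2Cl2). Its hydrolysis with aqueous acetic acid should open to the ester on the pseudo-axial oxygen (O2) by stereoelectronic control, which returns to the route at 17.

**Step 10.** The most likely failures are slow hemiacetal formation at the hindered C1 hydroxyl, and retro-aldol opening of ring A (C1–C10) or 1,3-acyl migration promoted by samarium alkoxides. Fallback: the two events are separated. Starting from 17, an Evans–Saksena reduction (Me4NBH(OAc)3, AcOH/MeCN, −20 °C) directed by the C1 hydroxyl gives the anti-diol F7. Acylation with isovaleric anhydride/DMAP at the equatorial C1 hydroxyl, in preference to the axially shielded C9 hydroxyl, returns to the route at 18.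

## Further compounds

F1 | step 5 | {[(3R,5S)-2-{[(tert-butyldimethylsilyl)oxy]methyl}-3,5-di(prop-1-en-2-yl)cyclohex-1-en-1-yl]oxy}trimethylsilane | C=C(C)[C@@H]1CC(O[Si](C)(C)C)=C(CO[Si](C)(C)C(C)(C)C)[C@H](C1)C(C)=C
F2 | step 2 | 6-(phenylsulfanyl)cyclohex-2-en-1-one (racemic) | O=C1C=CCCC1Sc1ccccc1
F3 | step 2 | (3S)-6-(phenylsulfanyl)-3-(prop-1-en-2-yl)cyclohexan-1-one (C6 epimers) | C=C(C)[C@@H]1CC(=O)C(Sc2ccccc2)CC1
F4 | step 2 | (3S)-6-(benzenesulfinyl)-3-(prop-1-en-2-yl)cyclohexan-1-one (diastereomers) | C=C(C)[C@@H]1CC(=O)C(S(=O)c2ccccc2)CC1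
F5 | step 7 | (2R,3R,5S)-2-[(1R,2S)-2-acetoxy-1-hydroxybut-3-en-1-yl]-2-{[(tert-butyldimethylsilyl)oxy]methyl}-3,5-di(prop-1-en-2-yl)cyclohexan-1-one | C=C(C)[C@@H]1CC(=O)[C@@]([C@@H](O)[C@@H](OC(C)=O)C=C)(CO[Si](C)(C)C(C)(C)C)[C@H](C1)C(C)=C
F6 | step 9 | 1,2-O-(1-methoxyethylidene) cyclic orthoacetate of 16 | C=C(C)[C@@H]1CC(=O)[C@@]2(CO[Si](C)(C)C(C)(C)C)[C@H](C1)C(C)=C[C@H](OC(C)(OC)O3)[C@@H]23
F7 | step 10 | (1R,2S,5R,7S,9S,10S)-14-[(tert-butyldimethylsilyl)oxy]-1,9-dihydroxyeudesma-3,11-dien-2-yl acetate | C=C(C)[C@@H]1C[C@H](O)[C@@]2(CO[Si](C)(C)C(C)(C)C)[C@H](C1)C(C)=C[C@H](OC(C)=O)[C@@H]2O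
A1 | alternative 1 | (5R)-2-methyl-5-(prop-1-en-2-yl)cyclohexan-1-one ((+)-dihydrocarvone, C2 epimers) | C=C(C)[C@@H]1CCC(C)C(=O)C1
A2 | alternative 1 | pent-1-en-3-one (ethyl vinyl ketone) | CCC(=O)C=C
A3 | alternative 1 | (7R,10R)-eudesma-4,11-dien-3-one (10-epi-α-cyperone) | C=C(C)[C@@H]1CC[C@@]2(C)C(C1)=C(C)C(=O)CC2
A4 | alternative 2 | (1Z,3S,5S,7E,9E)-10-acetoxy-3-[(tert-butyldimethylsilyl)oxy]-2-formyl-8-methyl-5-(prop-1-en-2-yl)deca-1,7,9-trien-1-yl 3-methylbutanoate | C=C(C)[C@@H](C/C=C(C)/C=C/OC(C)=O)C[C@H](O[Si](C)(C)C(C)(C)C)/C(C=O)=C/OC(=O)CC(C)C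
A5 | alternative 2 | (1R,2S,5R,7S,9S,10R)-2-acetoxy-9-[(tert-butyldimethylsilyl)oxy]-14-oxoeudesma-3,11-dien-1-yl 3-methylbutanoate | C=C(C)[C@@H]1C[C@H](O[Si](C)(C)C(C)(C)C)[C@@]2(C=O)[C@H](C1)C(C)=C[C@H](OC(C)=O)[C@@H]2OC(=O)CC(C)C
A6 | alternative 3 | 1,10-epoxide of (4E)-2,9-diacetoxy-14-[(tert-butyldimethylsilyl)oxy]germacra-4,11-diene | C=C(C)[C@@H]1C[C@H](OC(C)=O)[C@]2(CO[Si](C)(C)C(C)(C)C)O[C@H]2[C@@H](OC(C)=O)C/C(C)=C/C1
A7 | alternative 3 | (1R,2S,5R,7S,9S,10R)-2,9-diacetoxy-14-[(tert-butyldimethylsilyl)oxy]eudesma-3,11-dien-1-ol | C=C(C)[C@@H]1C[C@H](OC(C)=O)[C@@]2(CO[Si](C)(C)C(C)(C)C)[C@H](C1)C(C)=C[C@H](OC(C)=O)[C@@H]2O
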